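The numbers in the tables stem from a simulated flask for an exercise, noise included.

1. The green run levels near 16% of the X charged and the blue run near 5%, both from 0.20 M of X, so X seems to leave by other paths as well, and the path to J loses ground as the flask cools.

| flask | X | Q | temperature | remark | time |
|---|---|---|---|---|---|
| blue | 0.20 M | 0.030 M | −10 °C | run made earlier |  |
| green | 0.20 M | 0.045 M | 10 °C | run made earlier |  |
| teal | 0.10 M | 0.060 M | −10 °C | run made earlier |  |
| north-west | 0.20 M | 0.0600 M | 25 °C |  | 2.5 d |
| south-east | 0.20 M | 0.0600 M | −5 °C |  | 2.5 d |
| south-west | 0.20 M | 0.0600 M |  | at −5 °C until 20 h, from then on at 25 °C | 2.5 d |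

- blue (time / d: J / %): 1.25: 1; 2.50: 0; 4.00: 2; 6.00: 4; 10.0: 4; 15.0: 5
- green (time / d: J / %): 0.500: 8; 0.833: 11; 1.25: 12; 2.00: 13; 4.00: 18; 6.00: 16
- teal (time / d: J / %): 1.25: 2; 5.00: 4; 8.00: 3; 12.0: 3; 15.0: 6

(scatter of a reading: 1.5 percentage points)

* which flask leads in amount of J, in percent of the X charged ("all alike" within 1.5 percentage points) (north-west / south-east / south-west / all alike)
* how much J is there at the end, in percent of the X charged: north-west
* how much J is there at the end, in percent of the X charged: south-east
* how much J is there at the end, in percent of the X charged: south-west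

2. The teal run, with other charges of X and Q, ends at 6% against 5% in the blue run at the same temperature, a difference of 1 percentage point against a scatter of 1.5 points. My own reckoning therefore sets the Q charge aside and holds cX at the 0.20 M of the new flasks.

3. Call the share (a selectivity) the part of the X present that ends as J. It is taken to follow a ratio of two rate constants, so its logarithm runs straight in reciprocal temperature, and the green and blue readings give a slope of 36.0 kJ mol⁻¹. The warm share, the share at 25 °C, is then 34.6%, and the share at −5 °C is 6.80%.

4. The approach to the plateau is taken as first order. The green run stands at 8% after 0.500 d, which gives 1.39 d⁻¹, and the blue run stands at 2% after 4.00 d, which gives 0.128 d⁻¹. On a straight line in reciprocal temperature through these two values, the rate constant is 0.240 d⁻¹ at −5 °C, which lies between the two runs, and 6.72 d⁻¹ at 25 °C, an extrapolation beyond the warmest run.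

5. North-west finishes, since its relaxation time of 0.149 d is far shorter than 2.5 d, so I expect the warm share, 34.6%. South-east reaches its plateau in part, giving 3.06%. South-west has 18.1% of its course behind it at the change, and the remainder takes the warm share, giving 29.5%.

6. The forecast names north-west, with 30%, 6% and 28%: “North-west probably leads narrowly, but this is uncertain.” Its south-east value is twice mine.

    X → J (k = 0.0680 h⁻¹, Ea = 96.0 kJ mol⁻¹)
    2 X → G (k = 0.620 M⁻¹ h⁻¹, Ea = 54.0 kJ mol⁻¹)
    X + G → D (k = 0.920 M⁻¹ h⁻¹, Ea = 73.0 kJ mol⁻¹)
    G → L (k = 0.00800 h⁻¹, Ea = 95.0 kJ mol⁻¹)
    X + Q → Z (k = 0.480 M⁻¹ h⁻¹, Ea = 70.0 kJ mol⁻¹)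
    (constants at 25 °C)

The flasks give 31.8% in north-west, near the warm share of 34.6%, 3.24% in south-east and 25.1% in south-west, so north-west leads. In south-west the step of two X to G reached the midpoint of its turnover up to the end by 0.738 d, earlier than the warming at 0.83 d, and at the change X stood at 66.7%, against the 81.9% of the course I had reckoned as still to come, and J at 1.45%. That J plus the warm share of that X comes to 24.5%.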